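**Strategy.** The lower chroman (benzo ring A, pyran ring C) is disconnected across C2–C3 and O1–C8a, which excises formaldehyde. The feature exploited is that C3 and C8a both flank C4: as a C4 ketone, a 2-fluoroaryl benzyl ketone is acidic at C3 and activated for SNAr at the ortho carbon C8a of ring A. Base and formaldehyde then give the isoflavanone in one operation (hydroxymethylation, then fluoride displacement by the new alkoxide). The labile C3 centre is fixed by dynamic kinetic transfer hydrogenation, the C4 cation is trapped trans by the electron-rich aryl ring of a second, ketone-deactivated isoflavanone made the same way, and a second dynamic reduction plus global hydrogenolysis completes the upper isoflavan.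

Key step: step 5

Remark: the lower chroman has rings A (benzo) and C (pyran) with aryl ring B at C3, the upper isoflavan has rings D (benzo) and F (pyran) with aryl ring E, which carries C4 of the lower chroman; the SMILES is read as (3R,4S)-trans in the lower chroman and (3R) in the upper one, and paraformaldehyde serves as the source of formaldehyde 7.

**Step 1**
Reactants: 1 2'-fluoro-4'-hydroxyacetophenone
Product: 2 1-[4-(benzyloxy)-2-fluorophenyl]ethan-1-one
Conditions: BnBr, K2CO3, acetone, reflux
Reagents that add atoms: benzyl bromide, BrCc1ccccc1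
Why: Williamson ether synthesis; the para-acyl phenoxide is alkylated cleanly and is too weak a nucleophile to displace the ortho fluorine of another molecule.

**Step 2**
Reactants: 3 2,6-dimethoxyphenol
Product: 4 2-(benzyloxy)-1,3-dimethoxybenzene
Conditions: BnBr, K2CO3, DMF, 60 °C
Reagents that add atoms: benzyl bromide, BrCc1ccccc1
Why: Williamson ether synthesis masks the later C3' hydroxyl of ring B as a hydrogenolysable ether.

**Step 3**
Reactants: 4 2-(benzyloxy)-1,3-dimethoxybenzene
Product: 5 3-(benzyloxy)-1-bromo-2,4-dimethoxybenzene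
Conditions: NBS, MeCN, 0 °C to rt
Reagents that add atoms: N-bromosuccinimide, O=C1CCC(=O)N1Br
Why: Electrophilic aromatic bromination should occur para to one methoxy group and ortho to the other, as with 1,2,3-trialkoxybenzenes, because the flanked central benzyloxy group is twisted out of conjugation.

**Step 4**
Reactants: 2 1-[4-(benzyloxy)-2-fluorophenyl]ethan-1-one; 5 3-(benzyloxy)-1-bromo-2,4-dimethoxybenzene
Product: 6 1-[4-(benzyloxy)-2-fluorophenyl]-2-[3-(benzyloxy)-2,4-dimethoxyphenyl]ethan-1-one
Conditions: Pd2(dba)3 (cat.), Xantphos, K3PO4, toluene, 90 °C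
Reagents that add atoms: none
Why: Palladium-catalysed α-arylation of a ketone enolate (Buchwald–Hartwig type); zerovalent palladium inserts into the C–Br bond only, the C–F bond is inert, and the more acidic deoxybenzoin product rests as its enolate, which prevents a second arylation.

**Step 5**
Reactants: 6 1-[4-(benzyloxy)-2-fluorophenyl]-2-[3-(benzyloxy)-2,4-dimethoxyphenyl]ethan-1-one; 7 formaldehyde
Product: 9 racemic 7-(benzyloxy)-3-[3-(benzyloxy)-2,4-dimethoxyphenyl]chroman-4-one, via hydroxymethyl ketone 8 (not isolated)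
Conditions: (CH2O)n (2 equiv), Cs2CO3, DMSO, rt then 80 °C
Reagents that add atoms: none
Why: Cs2CO3 reversibly forms the enolate of 6 at the doubly activated benzylic carbon (the future C3), which adds to formaldehyde in a crossed aldol reaction (C2–C3), and the primary alkoxide of 8 then attacks the fluorine-bearing carbon ortho to the carbonyl (the future C8a) through a Meisenheimer adduct that loses fluoride (O1–C8a). The closest known reaction type is the tandem aldol–SNAr annulation of 2-fluoroaryl ketones to chroman-4-ones, joined here to the classical base-mediated hydroxymethylation of deoxybenzoins. Ring C closes by intramolecular addition–elimination at the arene, a six-membered closure in which oxygen attacks an sp2 carbon of ring A (formally 6-exo-trig with respect to the C8a=C8 bond, then loss of fluoride). C3 is the only new stereocentre; it is alpha to the ketone and configurationally labile, so it is formed racemic on purpose and is set in step 6. The step needs ring closure to win over dehydration of 8 to the alpha-methylene ketone and over a second hydroxymethylation: the irreversible, ketone-activated SNAr should drain the reversible aldol equilibria, since the enone can re-enter by conjugate addition of water and a cyclised bis-adduct can lose formaldehyde by retro-aldol cleavage. The C–F bond is the only leaving group ortho to the carbonyl, and the para benzyloxy group is inert.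

**Step 6**
Reactants: 9 racemic 7-(benzyloxy)-3-[3-(benzyloxy)-2,4-dimethoxyphenyl]chroman-4-one
Product: 10 (3R,4R)-7-(benzyloxy)-3-[3-(benzyloxy)-2,4-dimethoxyphenyl]chroman-4-ol (cis)
Conditions: RuCl(p-cymene)[(R,R)-TsDPEN] (cat.), HCO2H/Et3N (5:2), DMF, 40 °C
Reagents that add atoms: none
Why: Noyori–Ikariya asymmetric transfer hydrogenation with dynamic kinetic resolution; Et3N racemises C3 through the enol faster than reduction and the catalyst should reduce only the (3R)-ketone, hydride adding anti to the aryl group to give the cis (3R,4R) alcohol, the (R,R) ligand being chosen because it delivers (R)-benzylic alcohols from aryl ketones.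

**Step 7**
Reactants: 11 2-bromo-5-methoxyphenol
Product: 12 2-(benzyloxy)-1-bromo-4-methoxybenzene
Conditions: BnBr, K2CO3, DMF, rt
Reagents that add atoms: benzyl bromide, BrCc1ccccc1
Why: Williamson ether synthesis protects the future C2 hydroxyl of ring E.

**Step 8**
Reactants: 2 1-[4-(benzyloxy)-2-fluorophenyl]ethan-1-one; 12 2-(benzyloxy)-1-bromo-4-methoxybenzene
Product: 13 1-[4-(benzyloxy)-2-fluorophenyl]-2-[2-(benzyloxy)-4-methoxyphenyl]ethan-1-one
Conditions: Pd2(dba)3 (cat.), Xantphos, K3PO4, toluene, 90 °C
Reagents that add atoms: none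
Why: The same palladium-catalysed ketone α-arylation as in step 4, with the same chemoselectivity for C–Br over C–F.

**Step 9**
Reactants: 13 1-[4-(benzyloxy)-2-fluorophenyl]-2-[2-(benzyloxy)-4-methoxyphenyl]ethan-1-one; 7 formaldehyde
Product: 15 racemic 7-(benzyloxy)-3-[2-(benzyloxy)-4-methoxyphenyl]chroman-4-one, via hydroxymethyl ketone 14 (not isolated)
Conditions: (CH2O)n (2 equiv), Cs2CO3, DMSO, rt then 80 °C
Reagents that add atoms: none
Why: The same tandem aldol–SNAr annulation as in step 5 closes ring F; C3 is left racemic because it is set in step 11.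

**Step 10**
Reactants: 10 (3R,4R)-7-(benzyloxy)-3-[3-(benzyloxy)-2,4-dimethoxyphenyl]chroman-4-ol; 15 racemic 7-(benzyloxy)-3-[2-(benzyloxy)-4-methoxyphenyl]chroman-4-one
Product: 16 7-(benzyloxy)-3-{2-(benzyloxy)-5-[(3R,4S)-7-(benzyloxy)-3-[3-(benzyloxy)-2,4-dimethoxyphenyl]chroman-4-yl]-4-methoxyphenyl}chroman-4-one (both epimers at the labile C3 of the chromanone)
Conditions: 15 (3 equiv), BF3·OEt2 (20 mol%), 4 Å MS, CH2Cl2, −78 to −30 °C, slow addition of 10
Reagents that add atoms: none
Why: Friedel–Crafts alkylation; ionisation of the benzylic alcohol gives the C4 cation stabilised by the para C7 benzyloxy group, ring E of 15 attacks through its carbon para to the benzyloxy and ortho to the methoxy group (ring D is deactivated by the ketone), and approach anti to the C3 aryl group should set C4 trans (4S) while C3 (R) is not touched.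

**Step 11**
Reactants: 16 coupled ketone
Product: 17 (3R,4R)-7-(benzyloxy)-3-{2-(benzyloxy)-5-[(3R,4S)-7-(benzyloxy)-3-[3-(benzyloxy)-2,4-dimethoxyphenyl]chroman-4-yl]-4-methoxyphenyl}chroman-4-ol
Conditions: RuCl(p-cymene)[(R,R)-TsDPEN] (cat.), HCO2H/Et3N (5:2), DMF, 40 °C
Reagents that add atoms: none
Why: The same dynamic kinetic transfer hydrogenation as in step 6, under catalyst control and remote from the lower stereocentres, should give the cis (3R,4R) alcohol and thereby fix C3 of the upper chroman.

**Step 12**
Reactants: 17 coupled cis alcohol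
Product: 18 (3R,4S)-4-{4-hydroxy-5-[(3R)-7-hydroxychroman-3-yl]-2-methoxyphenyl}-3-(3-hydroxy-2,4-dimethoxyphenyl)chroman-7-ol (target)
Conditions: H2 (1 atm), Pd(OH)2/C, EtOH/AcOH (10:1), rt
Reagents that add atoms: none
Why: Palladium-catalysed hydrogenolysis should remove the four benzyl ethers and the para-oxygenated benzylic C4 hydroxyl of the upper chroman in one operation, while the C3 centres, the diarylmethine C4–H and the aryl alkyl ethers are not touched.

**Compound list**

1 | 2'-fluoro-4'-hydroxyacetophenone | CC(=O)c1ccc(O)cc1F | starting material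
2 | 1-[4-(benzyloxy)-2-fluorophenyl]ethan-1-one | CC(=O)c1ccc(OCc2ccccc2)cc1F | intermediate
3 | 2,6-dimethoxyphenol | COc1cccc(OC)c1O | starting material
4 | 2-(benzyloxy)-1,3-dimethoxybenzene | COc1cccc(OC)c1OCc1ccccc1 | intermediate
5 | 3-(benzyloxy)-1-bromo-2,4-dimethoxybenzene | COc1ccc(Br)c(OC)c1OCc1ccccc1 | intermediate
6 | 1-[4-(benzyloxy)-2-fluorophenyl]-2-[3-(benzyloxy)-2,4-dimethoxyphenyl]ethan-1-one | O=C(Cc1ccc(OC)c(OCc2ccccc2)c1OC)c1ccc(OCc2ccccc2)cc1F | intermediate
7 | formaldehyde (used as paraformaldehyde) | C=O | starting material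
8 | 1-[4-(benzyloxy)-2-fluorophenyl]-2-[3-(benzyloxy)-2,4-dimethoxyphenyl]-3-hydroxypropan-1-one (racemic, not isolated) | O=C(C(CO)c1ccc(OC)c(OCc2ccccc2)c1OC)c1ccc(OCc2ccccc2)cc1F | intermediate
9 | racemic 7-(benzyloxy)-3-[3-(benzyloxy)-2,4-dimethoxyphenyl]chroman-4-one | O=C1c2ccc(OCc3ccccc3)cc2OCC1c1ccc(OC)c(OCc2ccccc2)c1OC | intermediate
10 | (3R,4R)-7-(benzyloxy)-3-[3-(benzyloxy)-2,4-dimethoxyphenyl]chroman-4-ol | O[C@H]1c2ccc(OCc3ccccc3)cc2OC[C@H]1c1ccc(OC)c(OCc2ccccc2)c1OC | intermediate
11 | 2-bromo-5-methoxyphenol | COc1ccc(Br)c(O)c1 | starting material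
12 | 2-(benzyloxy)-1-bromo-4-methoxybenzene | COc1ccc(Br)c(OCc2ccccc2)c1 | intermediate
13 | 1-[4-(benzyloxy)-2-fluorophenyl]-2-[2-(benzyloxy)-4-methoxyphenyl]ethan-1-one | O=C(Cc1ccc(OC)cc1OCc1ccccc1)c1ccc(OCc2ccccc2)cc1F | intermediate
14 | 1-[4-(benzyloxy)-2-fluorophenyl]-2-[2-(benzyloxy)-4-methoxyphenyl]-3-hydroxypropan-1-one (racemic, not isolated) | O=C(C(CO)c1ccc(OC)cc1OCc1ccccc1)c1ccc(OCc2ccccc2)cc1F | intermediate
15 | racemic 7-(benzyloxy)-3-[2-(benzyloxy)-4-methoxyphenyl]chroman-4-one | O=C1c2ccc(OCc3ccccc3)cc2OCC1c1ccc(OC)cc1OCc1ccccc1 | intermediate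
16 | 7-(benzyloxy)-3-{2-(benzyloxy)-5-[(3R,4S)-7-(benzyloxy)-3-[3-(benzyloxy)-2,4-dimethoxyphenyl]chroman-4-yl]-4-methoxyphenyl}chroman-4-one (epimers at the chromanone C3) | COc1cc(OCc2ccccc2)c(C2COc3cc(OCc4ccccc4)ccc3C2=O)cc1[C@@H]1c2ccc(OCc3ccccc3)cc2OC[C@H]1c1ccc(OC)c(OCc2ccccc2)c1OC | intermediate
17 | (3R,4R)-7-(benzyloxy)-3-{2-(benzyloxy)-5-[(3R,4S)-7-(benzyloxy)-3-[3-(benzyloxy)-2,4-dimethoxyphenyl]chroman-4-yl]-4-methoxyphenyl}chroman-4-ol | COc1cc(OCc2ccccc2)c([C@@H]2COc3cc(OCc4ccccc4)ccc3[C@@H]2O)cc1[C@@H]1c2ccc(OCc3ccccc3)cc2OC[C@H]1c1ccc(OC)c(OCc2ccccc2)c1OC | intermediate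
18 | (3R,4S)-4-{4-hydroxy-5-[(3R)-7-hydroxychroman-3-yl]-2-methoxyphenyl}-3-(3-hydroxy-2,4-dimethoxyphenyl)chroman-7-ol | COc1cc(O)c([C@@H]2COc3cc(O)ccc3C2)cc1[C@@H]1c2ccc(O)cc2OC[C@H]1c1ccc(OC)c(O)c1OC | target

**Step count and risks**

Total steps: 12. Longest linear sequence: 8 steps (steps 2, 3, 4, 5, 6, 10, 11, 12).

Steps most likely to fail:

1. Step 10. The C4 cation may lose the C3 proton to give the 2H-chromene and be reprotonated, which would erode the configuration at C3. Ring A of un-ionised 10 or of the product may also compete as the nucleophile and lead to oligomers. Fallback: the route sets out from 9 and no longer relies on chirality transfer. NaBH4 in MeOH should reduce 9 to racemic 7-(benzyloxy)-3-[3-(benzyloxy)-2,4-dimethoxyphenyl]chroman-4-ol F1. The same BF3·OEt2 union with excess 15 should give the trans-configured coupled ketone that is racemic in the lower chroman F2. The transfer hydrogenation of step 11 then sets the upper centres and should give 17 together with its diastereomer bearing the (3S,4R) lower chroman F3. The two are diastereomers and are separated by preparative chromatography, and the route comes back at 17.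

2. Step 5. Dehydration of the aldol adduct to the alpha-methylene ketone and its Michael dimerisation with unreacted enolate may outrun the ring closure, because the hydroxyl is deprotonated only to a small extent. Fallback: the route sets out from 6 and brings in C2 at the formate oxidation level, where the oxygen nucleophile is an acidic enolate. Claisen formylation with HCO2Et and NaH in THF, then heating in DMF, should give by SNAr of the enolate oxygen the isoflavone 7-(benzyloxy)-3-[3-(benzyloxy)-2,4-dimethoxyphenyl]-4H-chromen-4-one F4. Transfer hydrogenation with RuCl(p-cymene)[(R,R)-TsDPEN] and HCO2H/Et3N (conjugate reduction, then dynamic kinetic reduction of the ketone) should give the cis alcohol, and the route comes back at 10.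

3. Step 11. Slow epimerisation or weak facial discrimination in the hindered, poorly soluble coupled ketone may leave the upper C3 centre as a mixture. Fallback: the route sets out from 15 and fixes this centre before the union. The conditions of step 6 should give (3R,4R)-7-(benzyloxy)-3-[2-(benzyloxy)-4-methoxyphenyl]chroman-4-ol F5. Dess–Martin periodinane then returns the enantioenriched ketone (3R)-7-(benzyloxy)-3-[2-(benzyloxy)-4-methoxyphenyl]chroman-4-one F6. Union with 10 under the conditions of step 10, kept at −78 °C to avoid enolisation, should give the single (3R)-epimer of the coupled ketone F7. LiBH(s-Bu)3 in THF at −78 °C should reduce it anti to the aryl group to the cis alcohol, and the route comes back at 17.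

**Further compounds**

F1 | step 10 | racemic 7-(benzyloxy)-3-[3-(benzyloxy)-2,4-dimethoxyphenyl]chroman-4-ol | OC1c2ccc(OCc3ccccc3)cc2OCC1c1ccc(OC)c(OCc2ccccc2)c1OC
F2 | step 10 | coupled ketone with trans lower chroman, racemic in the lower chroman | COc1cc(OCc2ccccc2)c(C2COc3cc(OCc4ccccc4)ccc3C2=O)cc1C1c2ccc(OCc3ccccc3)cc2OCC1c1ccc(OC)c(OCc2ccccc2)c1OC
F3 | step 10 | diastereomer of 17 with (3S,4R) lower chroman | COc1cc(OCc2ccccc2)c([C@@H]2COc3cc(OCc4ccccc4)ccc3[C@@H]2O)cc1[C@H]1c2ccc(OCc3ccccc3)cc2OC[C@@H]1c1ccc(OC)c(OCc2ccccc2)c1OC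
F4 | step 5 | 7-(benzyloxy)-3-[3-(benzyloxy)-2,4-dimethoxyphenyl]-4H-chromen-4-one | O=c1c(-c2ccc(OC)c(OCc3ccccc3)c2OC)coc2cc(OCc3ccccc3)ccc12
F5 | step 11 | (3R,4R)-7-(benzyloxy)-3-[2-(benzyloxy)-4-methoxyphenyl]chroman-4-ol | O[C@H]1c2ccc(OCc3ccccc3)cc2OC[C@H]1c1ccc(OC)cc1OCc1ccccc1
F6 | step 11 | (3R)-7-(benzyloxy)-3-[2-(benzyloxy)-4-methoxyphenyl]chroman-4-one | O=C1c2ccc(OCc3ccccc3)cc2OC[C@H]1c1ccc(OC)cc1OCc1ccccc1
F7 | step 11 | (3R)-7-(benzyloxy)-3-{2-(benzyloxy)-5-[(3R,4S)-7-(benzyloxy)-3-[3-(benzyloxy)-2,4-dimethoxyphenyl]chroman-4-yl]-4-methoxyphenyl}chroman-4-one | COc1cc(OCc2ccccc2)c([C@@H]2COc3cc(OCc4ccccc4)ccc3C2=O)cc1[C@@H]1c2ccc(OCc3ccccc3)cc2OC[C@H]1c1ccc(OC)c(OCc2ccccc2)c1OC
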